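**Remark on the structure.** The SMILES is read as written: all three ring olefins have the chain carbons cis (2Z, 4Z, 8Z), the arene is the free hydroquinone, and the configurations are 6S, 7S, 10S, 11R, 12S, 14S, 15R. Positions are numbered C1 (lactam carbonyl) to C15 (benzylic carbon), C16–C21 for the arene, N on C20, OH on C18 and C21.

## The problem

- The target is a 19-membered ansa lactam in which the C1–C15 chain bridges the meta positions C16 and C20 of a 2-aminohydroquinone. No simple building block holds this connectivity, so the chain must be built and then closed.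
- The ring holds three cis olefins: trisubstituted C2=C3 and C8=C9 (each in the less stable geometry, C1 cis to C4 and C7 cis to C10) and disubstituted C4=C5. The (2Z,4Z)-dienamide isomerises with acid, light or metal hydrides, and a (2Z)-acid of this kind cannot be activated without risk to C2=C3.
- Seven stereocentres fall into three groups: C6/C7 (OMe/O-carbamate syn), C10/C11/C12 (Me/OMe syn, OMe/OMe anti) and C14/C15 (Me/OMe syn).
- The groups are insulated by the C8=C9 olefin and the C13 methylene. C15 can be set together with C14, and C12 can support C11/C10 through a Felkin preference, but C12 itself and the C6/C7 pair need reagent control.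
- Sensitive groups are the aminohydroquinone (air oxidation), the primary carbamate on allylic C7, the C6 methyl ether (allylic to the diene, ionises with acid) and the α-oxygenated aldehydes that chain extension requires.
- The feature that makes the key step possible is C4=C5. It is the only ring olefin whose two carbons carry nothing but ring neighbours (sp2 C3 and the methoxy carbon C6), so it can pass through ring closure as a C4≡C5 triple bond. A 19-membered ring holds the linear C3–C4≡C5–C6 unit without strain, and cis reduction afterwards gives 4Z by mechanism.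

## Retrosynthesis

**Arene oxidation level.** Target 33 is taken back to quinone 32 and from there to the dimethyl ether 31 (cuts: two aryl O–Me bonds). The hydroquinone is released last, by reduction, so that no free aminohydroquinone is carried. The forward step must oxidise the para-dimethoxyanilide without touching diene or carbamate.

**Carbamate and C4=C5.** 31 comes from alcohol 29 (C7 O–C(O) bond), 29 from silyl ether 28, and 28 from cycloalkyne 27 by addition of two hydrogens across C4≡C5. The labile Z,Z-diene then exists for only four steps. The forward reduction must be cis and must spare the two trisubstituted olefins.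

**Key cut, C4≡C5.** 27 is opened to the acyclic diyne 26 by ring-closing alkyne metathesis. Against the neighbouring N–C1 cut, this closes the ring at a non-polar, non-stereogenic bond, needs no activated (2Z)-acid on an advanced intermediate, and delivers the olefin geometry through the following syn reduction. 26 has no ring and both alkynes are simple methyl-capped units.

**Amide.** 26 is cut at N–C1 into aniline 21 and the six-carbon acid 24, which is made from but-2-ynal 22 through ester 23 by Z-selective olefination. Formed intermolecularly on a cheap acid, the amide is no longer a ring-closing problem.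

**C5 alkyne and C6/C7.** 21 comes from nitroarene 20, and 20 from terminal alkyne 19. The alkyne carbon C5 is the acyl carbon of aldol adduct 16, reached through 17 and aldehyde 18. The C6–C7 bond is cut to Z-enal 13 and glycolate thioimide 15 (from 14). An auxiliary-controlled syn glycolate aldol sets both oxygen-bearing centres at once, independent of the remote C10 centre.

**C8=C9.** 13 is taken back through alcohol 12 and Z-enoate 11 to aldehyde 10 (cut C8=C9). The Z-α-methyl enoate is the natural product of a Still–Gennari olefination, and the same reagent serves for 23.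

**C10–C11 and C12–O.** 10 comes from alkene 9 by ozonolysis, 9 from diol 8, and 8 (through benzoate 7) from α-benzoyloxy aldehyde 6 by crotylboration (cut C10–C11). Since C11 and C12 both end as methyl ethers, a diol that is methylated twice saves protecting-group steps. 6 is cut at C12–O to aldehyde 5, so C12 is set by enamine catalysis.

**C11, C14–C15.** 5 comes from alkene 4 by hydroformylation (adds C11 and leaves C13 as CH2). 4 comes from alcohol 3, and 3 from aldehyde 2 by crotylboration (cut C14–C15), which sets the Me/OH syn pair in one step. 2 is the methyl ether of commercial 1.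

## Roads not taken

**Alternative 1:** cut N–C1 (the route most chemists would draw first). The forward key step is macrolactamisation of seco amino acid A1 to 28. This activates a (2Z,4Z)-dienoic acid on the most advanced intermediate, where C2=C3 can be lost through reversible addition of the activating nucleophile or through a ketene. The carboxyl oxygen can also add to C5. The aniline, flanked by a methoxy group, is a poor nucleophile, so activation would have to be forceful and long, and A1 needs extra steps to unmask acid and amine. In the chosen plan the same amide is made intermolecularly from 24, where any loss of geometry costs only a six-carbon reagent, and the diene appears after ring closure.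

**Alternative 2:** cut C4=C5 as an olefin. The forward key step is Z-selective ring-closing olefin metathesis of tetraene A2 to 31. A2 would be several steps shorter (a vinyl group at C5 from a γ-methoxyallylboration of 13, no silyl ether, no alkyne). However, nothing in A2 biases the geometry of the new olefin; the catalyst alone must deliver Z. The diene terminus gives a stabilised vinyl alkylidene, kinetically Z-selective catalysts tolerate N–H groups poorly, and secondary metathesis or hydride isomerisation would erode the diene. The alkyne route spends steps to make the geometry a consequence of mechanism.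

**Alternative 3:** cut C7–C8. The forward key step is an intramolecular Nozaki–Hiyama–Kishi reaction (CrCl2, NiCl2) of iodo aldehyde A3 to 29, closing the ring and creating C7 together. The aldehyde of A3 is α-methoxy, and its α-carbon C6 is also allylic to the diene, so enolisation toward a conjugated trienol ether threatens C6. The Felkin preference of α-alkoxy aldehydes favours the 6,7-anti isomer, the wrong one, with ring conformation as the only other control. The diene would also have to be carried through the chain assembly. The chosen plan sets C6/C7 with an auxiliary on a stable acyclic intermediate.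

Key step: step 21

## Route

Step 1
Reactants: 1 2-hydroxy-5-methoxy-3-nitrobenzaldehyde
Product: 2 2,5-dimethoxy-3-nitrobenzaldehyde
Conditions: MeI, K2CO3, DMF, 40 °C
Reagents that add atoms: iodomethane, CI
Why: Williamson methylation of the acidic ortho-nitrophenol; aldehyde and nitro group should be untouched.

Step 2
Reactants: 2 2,5-dimethoxy-3-nitrobenzaldehyde
Product: 3 (1R,2S)-1-(2,5-dimethoxy-3-nitrophenyl)-2-methylbut-3-en-1-ol
Conditions: cis-2-butene, n-BuLi, KOt-Bu, THF, −78 to −45 °C; (+)-Ipc2BOMe; BF3·OEt2; then 2, −78 °C; NaOH, H2O2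
Reagents that add atoms: cis-2-butene, C/C=C\C, delivered as B-[(Z)-but-2-enyl]bis(isopinocampheyl)borane, C/C=C\CB([C@H]1C[C@H]2C[C@@H]([C@@H]1C)C2(C)C)[C@H]1C[C@H]2C[C@@H]([C@@H]1C)C2(C)C
Why: Brown crotylboration through a closed chair transition state; the Z-crotyl unit gives the C14-Me/C15-OH syn pair and the isopinocampheyl groups derived from (−)-α-pinene direct attack to the Re face of the aldehyde, giving 15R,14S.

Step 3
Reactants: 3 (1R,2S)-1-(2,5-dimethoxy-3-nitrophenyl)-2-methylbut-3-en-1-ol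
Product: 4 (3S,4R)-4-(2,5-dimethoxy-3-nitrophenyl)-4-methoxy-3-methylbut-1-ene
Conditions: NaH, MeI, THF/DMF, 0 °C to rt
Reagents that add atoms: iodomethane, CI
Why: Williamson methylation of the benzylic alkoxide; it removes the hydroxyl that would otherwise form a lactol with the aldehyde of step 4.

Step 4
Reactants: 4 (3S,4R)-4-(2,5-dimethoxy-3-nitrophenyl)-4-methoxy-3-methylbut-1-ene
Product: 5 (4S,5R)-5-(2,5-dimethoxy-3-nitrophenyl)-5-methoxy-4-methylpentanal
Conditions: Rh(acac)(CO)2 (1 mol %), Xantphos, CO/H2 (1:1, 10 bar), toluene, 70 °C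
Reagents that add atoms: carbon monoxide, [C-]#[O+]
Why: Rhodium-catalysed hydroformylation; the wide-bite-angle diphosphine should place the formyl group (C11) on the terminal carbon of the monosubstituted olefin, leaving C13 as CH2 and C14 untouched.

Step 5
Reactants: 5 (4S,5R)-5-(2,5-dimethoxy-3-nitrophenyl)-5-methoxy-4-methylpentanal
Product: 6 (2S,4S,5R)-5-(2,5-dimethoxy-3-nitrophenyl)-5-methoxy-4-methyl-1-oxopentan-2-yl benzoate
Conditions: (S)-2-(triphenylmethyl)pyrrolidine (10 mol %), (PhCO2)2, hydroquinone (10 mol %), THF, 0 °C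
Reagents that add atoms: dibenzoyl peroxide, O=C(OOC(=O)c1ccccc1)c1ccccc1
Why: Enamine-catalysed α-benzoyloxylation of an aldehyde; the trityl group of the (S)-catalyst shields one face of the E-enamine, so the peroxide oxygen should be taken up on the other face to give 12S under catalyst control, the nearest stereocentre (C14) being two atoms away.

Step 6
Reactants: 6 (2S,4S,5R)-5-(2,5-dimethoxy-3-nitrophenyl)-5-methoxy-4-methyl-1-oxopentan-2-yl benzoate
Product: 8 (3S,4R,5S,7S,8R)-8-(2,5-dimethoxy-3-nitrophenyl)-8-methoxy-3,7-dimethyloct-1-ene-4,5-diol, via benzoate 7 (not isolated)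
Conditions: B-[(Z)-but-2-enyl]bis(isopinocampheyl)borane (made as in step 2), THF, −78 °C; NaOH, H2O2; then K2CO3, MeOH, rt
Reagents that add atoms: cis-2-butene, C/C=C\C, delivered as B-[(Z)-but-2-enyl]bis(isopinocampheyl)borane, C/C=C\CB([C@H]1C[C@H]2C[C@@H]([C@@H]1C)C2(C)C)[C@H]1C[C@H]2C[C@@H]([C@@H]1C)C2(C)C
Why: Brown crotylboration with the reagent of step 2; the Z-crotyl unit gives 10,11-syn, and the Re-face attack imposed by the reagent coincides with the Felkin (polar) preference of the α-acyloxy aldehyde, giving 11,12-anti (10S,11R). Benzoate migration is harmless because methanolysis then frees both hydroxyls.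

Step 7
Reactants: 8 (3S,4R,5S,7S,8R)-8-(2,5-dimethoxy-3-nitrophenyl)-8-methoxy-3,7-dimethyloct-1-ene-4,5-diol
Product: 9 (3S,4R,5S,7S,8R)-8-(2,5-dimethoxy-3-nitrophenyl)-4,5,8-trimethoxy-3,7-dimethyloct-1-ene
Conditions: NaH, MeI, THF/DMF, 0 °C to rt
Reagents that add atoms: iodomethane, CI
Why: Double Williamson methylation; both C11 and C12 end as methyl ethers, so the diol needs no differentiation.

Step 8
Reactants: 9 (3S,4R,5S,7S,8R)-8-(2,5-dimethoxy-3-nitrophenyl)-4,5,8-trimethoxy-3,7-dimethyloct-1-ene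
Product: 10 (2R,3R,4S,6S,7R)-7-(2,5-dimethoxy-3-nitrophenyl)-3,4,7-trimethoxy-2,6-dimethylheptanal
Conditions: O3, CH2Cl2/MeOH, −78 °C; PPh3
Reagents that add atoms: ozone, [O-][O+]=O
Why: Ozonolysis of the only olefin with reductive work-up; the nitro group deactivates the arene toward ozone, and the aldehyde is used crude to protect C10.

Step 9
Reactants: 10 (2R,3R,4S,6S,7R)-7-(2,5-dimethoxy-3-nitrophenyl)-3,4,7-trimethoxy-2,6-dimethylheptanal
Product: 11 methyl (2Z,4S,5R,6S,8S,9R)-9-(2,5-dimethoxy-3-nitrophenyl)-5,6,9-trimethoxy-2,4,8-trimethylnon-2-enoate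
Conditions: (CF3CH2O)2P(O)CH(CH3)CO2CH3, KN(SiMe3)2, 18-crown-6, THF, −78 °C
Reagents that add atoms: methyl 2-[bis(2,2,2-trifluoroethoxy)phosphoryl]propanoate, COC(=O)C(C)P(=O)(OCC(F)(F)F)OCC(F)(F)F
Why: Still–Gennari olefination; fast elimination from the kinetic adduct of the electron-poor phosphonate with a dissociated potassium ion should give the Z-trisubstituted enoate (C7 cis to C10) at a temperature that spares C10.

Step 10
Reactants: 11 methyl (2Z,4S,5R,6S,8S,9R)-9-(2,5-dimethoxy-3-nitrophenyl)-5,6,9-trimethoxy-2,4,8-trimethylnon-2-enoate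
Product: 12 (2Z,4S,5R,6S,8S,9R)-9-(2,5-dimethoxy-3-nitrophenyl)-5,6,9-trimethoxy-2,4,8-trimethylnon-2-en-1-ol
Conditions: i-Bu2AlH, CH2Cl2, −78 °C
Reagents that add atoms: none
Why: 1,2-Reduction of the enoate by the aluminium hydride; the olefin geometry is retained and the nitro group should survive at this temperature.

Step 11
Reactants: 12 (2Z,4S,5R,6S,8S,9R)-9-(2,5-dimethoxy-3-nitrophenyl)-5,6,9-trimethoxy-2,4,8-trimethylnon-2-en-1-ol
Product: 13 (2Z,4S,5R,6S,8S,9R)-9-(2,5-dimethoxy-3-nitrophenyl)-5,6,9-trimethoxy-2,4,8-trimethylnon-2-enal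
Conditions: MnO2, CH2Cl2, rt
Reagents that add atoms: none
Why: Allylic oxidation on the manganese dioxide surface under neutral conditions, which should keep the Z-enal from isomerising; the enal is used at once.

Step 12
Reactants: 14 (4R)-4-benzyl-1,3-thiazolidine-2-thione
Product: 15 1-[(4R)-4-benzyl-2-thioxo-1,3-thiazolidin-3-yl]-2-methoxyethan-1-one
Conditions: CH3OCH2COCl, Et3N, DMAP (cat.), CH2Cl2, 0 °C
Reagents that add atoms: methoxyacetyl chloride, COCC(Cl)=O
Why: N-Acylation of the thiazolidinethione auxiliary with an acid chloride.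

Step 13
Reactants: 13 (2Z,4S,5R,6S,8S,9R)-9-(2,5-dimethoxy-3-nitrophenyl)-5,6,9-trimethoxy-2,4,8-trimethylnon-2-enal; 15 1-[(4R)-4-benzyl-2-thioxo-1,3-thiazolidin-3-yl]-2-methoxyethan-1-one
Product: 16 (2R,3S,4Z,6S,7R,8S,10S,11R)-1-[(4R)-4-benzyl-2-thioxo-1,3-thiazolidin-3-yl]-11-(2,5-dimethoxy-3-nitrophenyl)-3-hydroxy-2,7,8,11-tetramethoxy-4,6,10-trimethylundec-4-en-1-one
Conditions: 15, TiCl4, i-Pr2NEt, N-methyl-2-pyrrolidinone, CH2Cl2, −78 °C; then 13
Reagents that add atoms: none
Why: Evans-type syn glycolate aldol through the chlorotitanium Z-enolate of the thiazolidinethione in a Zimmerman–Traxler chair; the (4R)-benzyl group should fix the enolate face and give the syn pair that becomes 6S,7S, overriding the remote C10 centre.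

Step 14
Reactants: 16 (2R,3S,4Z,6S,7R,8S,10S,11R)-1-[(4R)-4-benzyl-2-thioxo-1,3-thiazolidin-3-yl]-11-(2,5-dimethoxy-3-nitrophenyl)-3-hydroxy-2,7,8,11-tetramethoxy-4,6,10-trimethylundec-4-en-1-one
Product: 17 (2R,3S,4Z,6S,7R,8S,10S,11R)-1-[(4R)-4-benzyl-2-thioxo-1,3-thiazolidin-3-yl]-3-[(tert-butyldimethylsilyl)oxy]-11-(2,5-dimethoxy-3-nitrophenyl)-2,7,8,11-tetramethoxy-4,6,10-trimethylundec-4-en-1-one
Conditions: t-BuMe2SiOTf, 2,6-lutidine, CH2Cl2, −78 to 0 °C
Reagents that add atoms: tert-butyldimethylsilyl triflate, CC(C)(C)[Si](C)(C)OS(=O)(=O)C(F)(F)F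
Why: Silylation of the hindered allylic alcohol with the silyl triflate; the ether blocks retro-aldol cleavage and carries C7–O through the base and catalyst steps that follow.

Step 15
Reactants: 17 (2R,3S,4Z,6S,7R,8S,10S,11R)-1-[(4R)-4-benzyl-2-thioxo-1,3-thiazolidin-3-yl]-3-[(tert-butyldimethylsilyl)oxy]-11-(2,5-dimethoxy-3-nitrophenyl)-2,7,8,11-tetramethoxy-4,6,10-trimethylundec-4-en-1-one
Product: 19 tert-butyl{[(3S,4S,5Z,7S,8R,9S,11S,12R)-12-(2,5-dimethoxy-3-nitrophenyl)-3,8,9,12-tetramethoxy-5,7,11-trimethyldodec-5-en-1-yn-4-yl]oxy}dimethylsilane, via aldehyde 18 (not isolated)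
Conditions: i-Bu2AlH, CH2Cl2, −78 °C; then CH3C(O)C(N2)P(O)(OMe)2, K2CO3, MeOH, 0 °C to rt
Reagents that add atoms: dimethyl (1-diazo-2-oxopropyl)phosphonate, COP(=O)(OC)C(=[N+]=[N-])C(C)=O
Why: The hydride cleaves the thioimide to the aldehyde through a stable tetrahedral aluminate, releasing the auxiliary; Ohira–Bestmann (Seyferth–Gilbert) homologation then gives the terminal alkyne under carbonate conditions mild enough for the α-methoxy centre.

Step 16
Reactants: 19 tert-butyl{[(3S,4S,5Z,7S,8R,9S,11S,12R)-12-(2,5-dimethoxy-3-nitrophenyl)-3,8,9,12-tetramethoxy-5,7,11-trimethyldodec-5-en-1-yn-4-yl]oxy}dimethylsilane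
Product: 20 tert-butyl{[(4S,5S,6Z,8S,9R,10S,12S,13R)-13-(2,5-dimethoxy-3-nitrophenyl)-4,9,10,13-tetramethoxy-6,8,12-trimethyltridec-6-en-2-yn-5-yl]oxy}dimethylsilane
Conditions: LiN(SiMe3)2, THF, −78 °C; MeOTf
Reagents that add atoms: methyl triflate, COS(=O)(=O)C(F)(F)F
Why: Deprotonation of the terminal alkyne by the amide base (tolerated by the nitroarene, unlike an alkyllithium) and C-methylation; the methyl cap makes but-2-yne the leaving fragment of step 21.

Step 17
Reactants: 20 tert-butyl{[(4S,5S,6Z,8S,9R,10S,12S,13R)-13-(2,5-dimethoxy-3-nitrophenyl)-4,9,10,13-tetramethoxy-6,8,12-trimethyltridec-6-en-2-yn-5-yl]oxy}dimethylsilane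
Product: 21 3-[(1R,2S,4S,5R,6S,7Z,9S,10S)-9-[(tert-butyldimethylsilyl)oxy]-1,4,5,10-tetramethoxy-2,6,8-trimethyltridec-7-en-11-yn-1-yl]-2,5-dimethoxyaniline
Conditions: Zn, NH4Cl, MeOH/H2O, 50 °C
Reagents that add atoms: none
Why: Dissolving-metal reduction of the nitroarene to the aniline; the alkyne, the olefin and the silyl ether should not be touched.

Step 18
Reactants: 22 but-2-ynal
Product: 23 methyl (2Z)-2-methylhex-2-en-4-ynoate
Conditions: (CF3CH2O)2P(O)CH(CH3)CO2CH3, KN(SiMe3)2, 18-crown-6, THF, −78 °C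
Reagents that add atoms: methyl 2-[bis(2,2,2-trifluoroethoxy)phosphoryl]propanoate, COC(=O)C(C)P(=O)(OCC(F)(F)F)OCC(F)(F)F
Why: Still–Gennari olefination as in step 9; it should give the Z-enynoate in which C1 is cis to the alkyne carbon C4.

Step 19
Reactants: 23 methyl (2Z)-2-methylhex-2-en-4-ynoate
Product: 24 (2Z)-2-methylhex-2-en-4-ynoic acid
Conditions: LiOH, THF/H2O, 0 °C; dilute HCl
Reagents that add atoms: lithium hydroxide, [Li+].[OH-]
Why: Saponification by acyl–oxygen cleavage; without transition-metal salts or strong acid the Z-enynoic acid should neither isomerise nor lactonise.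

Step 20
Reactants: 21 3-[(1R,2S,4S,5R,6S,7Z,9S,10S)-9-[(tert-butyldimethylsilyl)oxy]-1,4,5,10-tetramethoxy-2,6,8-trimethyltridec-7-en-11-yn-1-yl]-2,5-dimethoxyaniline; 24 (2Z)-2-methylhex-2-en-4-ynoic acid
Product: 26 (2Z)-N-{3-[(1R,2S,4S,5R,6S,7Z,9S,10S)-9-[(tert-butyldimethylsilyl)oxy]-1,4,5,10-tetramethoxy-2,6,8-trimethyltridec-7-en-11-yn-1-yl]-2,5-dimethoxyphenyl}-2-methylhex-2-en-4-ynamide, via acid chloride 25 (not isolated)
Conditions: 24, 1-chloro-N,N,2-trimethylprop-1-en-1-amine, CH2Cl2, 0 °C; then 21, pyridine, 0 °C to rt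
Reagents that add atoms: none
Why: The α-chloroenamine forms the acid chloride under neutral conditions and the aniline is acylated without a nucleophilic catalyst, so C2=C3 should not isomerise by addition–elimination; an excess of the cheap acid can be used.

Step 21
Reactants: 26 (2Z)-N-{3-[(1R,2S,4S,5R,6S,7Z,9S,10S)-9-[(tert-butyldimethylsilyl)oxy]-1,4,5,10-tetramethoxy-2,6,8-trimethyltridec-7-en-11-yn-1-yl]-2,5-dimethoxyphenyl}-2-methylhex-2-en-4-ynamide
Product: 27 cycloalkyne lactam (4,5-didehydro-7-O-tert-butyldimethylsilyl-7-O-decarbamoyl-18,21-di-O-methyl derivative of 33; 2Z,8Z; 6S,7S,10S,11R,12S,14S,15R)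
Conditions: [Mo(≡CC6H4OMe-4)(OSiPh3)3] (20 mol %), 5 Å molecular sieves, toluene (2 mM), 80 °C
Reagents that add atoms: none
Why: Ring-closing alkyne metathesis: the molybdenum alkylidyne adds to one methyl-capped alkyne to give a metallacyclobutadiene, cycloreverts to a substrate-bound alkylidyne with loss of a butyne half, and repeats the sequence with the second alkyne of the same molecule. The closest known reaction type is the closure of macrocyclic 1,3-enynes from an enyne and an oxygenated alkyne with triarylsilanolate molybdenum alkylidynes, followed by Z-selective semireduction. The 19-membered ring is closed by metathetic union of C4 and C5, an exchange of two alkylidyne units with no nucleophile–electrophile pairing, and but-2-yne is trapped by the sieves so that the closure is driven forward. No stereocentre is formed; the alkylidyne does not react with olefins, so the seven stereocentres and the two trisubstituted Z olefins should pass unchanged. The step needs ring closure to win over oligomerisation, which high dilution and the chain fold imposed by the two Z olefins and the meta-bridged arene should secure. It also needs tolerance of the anilide N–H, which is held in a hydrogen bond to the ortho-methoxy group and is not acidic enough to protonate the silanolate ligands. The linear C3–C4≡C5–C6 unit fits a ring of this size without strain.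

Step 22
Reactants: 27 cycloalkyne lactam
Product: 28 7-O-tert-butyldimethylsilyl-7-O-decarbamoyl-18,21-di-O-methyl derivative of 33 (2Z,4Z,8Z)
Conditions: Zn (activated with Cu(OAc)2 and AgNO3), MeOH/H2O, 45 °C
Reagents that add atoms: none
Why: Semireduction by the zinc–copper–silver couple: two hydrogens are delivered to the same face of the triple bond, giving 4Z; the couple reduces conjugated and propargylically oxygenated alkynes and should leave the trisubstituted olefins and the enamide alone.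

Step 23
Reactants: 28 7-O-tert-butyldimethylsilyl-7-O-decarbamoyl-18,21-di-O-methyl derivative of 33
Product: 29 7-O-decarbamoyl-18,21-di-O-methyl derivative of 33 (free C7 hydroxyl)
Conditions: Bu4NF, AcOH, THF, 0 °C to rt
Reagents that add atoms: none
Why: Fluoride cleavage of the silyl ether, buffered with acetic acid so that the dienamide meets no strong base.

Step 24
Reactants: 29 7-O-decarbamoyl-18,21-di-O-methyl derivative of 33
Product: 31 18,21-di-O-methyl ether of 33, via trichloroacetylcarbamate 30 (not isolated)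
Conditions: Cl3CC(O)NCO, CH2Cl2, −20 °C; then K2CO3, MeOH, 0 °C
Reagents that add atoms: trichloroacetyl isocyanate, O=C=NC(=O)C(Cl)(Cl)Cl
Why: The only free hydroxyl adds to the acyl isocyanate and mild methanolysis removes the trichloroacetyl group, the standard way to a primary carbamate on a hindered secondary alcohol.

Step 25
Reactants: 31 18,21-di-O-methyl ether of 33
Product: 33 [(4Z,6Z,8S,9S,10Z,12S,13R,14S,16S,17R)-20,22-dihydroxy-8,13,14,17-tetramethoxy-4,10,12,16-tetramethyl-3-oxo-2-azabicyclo[16.3.1]docosa-1(22),4,6,10,18,20-hexaen-9-yl] carbamate, via quinone 32 (not isolated)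
Conditions: (NH4)2Ce(NO3)6, MeCN/H2O, 0 °C; then Na2S2O4, EtOAc/H2O, argon
Reagents that add atoms: water, O
Why: Oxidative demethylation of the para-dimethoxyanilide by tetravalent cerium (arene radical cation, attack of water, loss of methanol) should give the para-quinone; dithionite then reduces it to the hydroquinone under non-acidic conditions that spare the carbamate, the dienamide and the allylic ethers.

## Compound list

1 | 2-hydroxy-5-methoxy-3-nitrobenzaldehyde | O=Cc1cc(OC)cc([N+](=O)[O-])c1O | starting material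
2 | 2,5-dimethoxy-3-nitrobenzaldehyde | O=Cc1cc(OC)cc([N+](=O)[O-])c1OC | intermediate
3 | (1R,2S)-1-(2,5-dimethoxy-3-nitrophenyl)-2-methylbut-3-en-1-ol | C=C[C@H](C)[C@@H](O)c1cc(OC)cc([N+](=O)[O-])c1OC | intermediate
4 | (3S,4R)-4-(2,5-dimethoxy-3-nitrophenyl)-4-methoxy-3-methylbut-1-ene | C=C[C@H](C)[C@@H](OC)c1cc(OC)cc([N+](=O)[O-])c1OC | intermediate
5 | (4S,5R)-5-(2,5-dimethoxy-3-nitrophenyl)-5-methoxy-4-methylpentanal | O=CCC[C@H](C)[C@@H](OC)c1cc(OC)cc([N+](=O)[O-])c1OC | intermediate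
6 | (2S,4S,5R)-5-(2,5-dimethoxy-3-nitrophenyl)-5-methoxy-4-methyl-1-oxopentan-2-yl benzoate | O=C[C@@H](OC(=O)c2ccccc2)C[C@H](C)[C@@H](OC)c1cc(OC)cc([N+](=O)[O-])c1OC | intermediate
7 | (3S,4R,5S,7S,8R)-8-(2,5-dimethoxy-3-nitrophenyl)-4-hydroxy-8-methoxy-3,7-dimethyloct-1-en-5-yl benzoate | C=C[C@H](C)[C@@H](O)[C@@H](OC(=O)c2ccccc2)C[C@H](C)[C@@H](OC)c1cc(OC)cc([N+](=O)[O-])c1OC | intermediate
8 | (3S,4R,5S,7S,8R)-8-(2,5-dimethoxy-3-nitrophenyl)-8-methoxy-3,7-dimethyloct-1-ene-4,5-diol | C=C[C@H](C)[C@@H](O)[C@@H](O)C[C@H](C)[C@@H](OC)c1cc(OC)cc([N+](=O)[O-])c1OC | intermediate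
9 | (3S,4R,5S,7S,8R)-8-(2,5-dimethoxy-3-nitrophenyl)-4,5,8-trimethoxy-3,7-dimethyloct-1-ene | C=C[C@H](C)[C@@H](OC)[C@@H](OC)C[C@H](C)[C@@H](OC)c1cc(OC)cc([N+](=O)[O-])c1OC | intermediate
10 | (2R,3R,4S,6S,7R)-7-(2,5-dimethoxy-3-nitrophenyl)-3,4,7-trimethoxy-2,6-dimethylheptanal | O=C[C@H](C)[C@@H](OC)[C@@H](OC)C[C@H](C)[C@@H](OC)c1cc(OC)cc([N+](=O)[O-])c1OC | intermediate
11 | methyl (2Z,4S,5R,6S,8S,9R)-9-(2,5-dimethoxy-3-nitrophenyl)-5,6,9-trimethoxy-2,4,8-trimethylnon-2-enoate | COC(=O)/C(C)=C\[C@H](C)[C@@H](OC)[C@@H](OC)C[C@H](C)[C@@H](OC)c1cc(OC)cc([N+](=O)[O-])c1OC | intermediate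
12 | (2Z,4S,5R,6S,8S,9R)-9-(2,5-dimethoxy-3-nitrophenyl)-5,6,9-trimethoxy-2,4,8-trimethylnon-2-en-1-ol | OC/C(C)=C\[C@H](C)[C@@H](OC)[C@@H](OC)C[C@H](C)[C@@H](OC)c1cc(OC)cc([N+](=O)[O-])c1OC | intermediate
13 | (2Z,4S,5R,6S,8S,9R)-9-(2,5-dimethoxy-3-nitrophenyl)-5,6,9-trimethoxy-2,4,8-trimethylnon-2-enal | O=C/C(C)=C\[C@H](C)[C@@H](OC)[C@@H](OC)C[C@H](C)[C@@H](OC)c1cc(OC)cc([N+](=O)[O-])c1OC | intermediate
14 | (4R)-4-benzyl-1,3-thiazolidine-2-thione | S=C1SC[C@@H](Cc2ccccc2)N1 | starting material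
15 | 1-[(4R)-4-benzyl-2-thioxo-1,3-thiazolidin-3-yl]-2-methoxyethan-1-one | COCC(=O)N1C(=S)SC[C@H]1Cc1ccccc1 | intermediate
16 | (2R,3S,4Z,6S,7R,8S,10S,11R)-1-[(4R)-4-benzyl-2-thioxo-1,3-thiazolidin-3-yl]-11-(2,5-dimethoxy-3-nitrophenyl)-3-hydroxy-2,7,8,11-tetramethoxy-4,6,10-trimethylundec-4-en-1-one | S=C1SC[C@@H](Cc2ccccc2)N1C(=O)[C@H](OC)[C@@H](O)/C(C)=C\[C@H](C)[C@@H](OC)[C@@H](OC)C[C@H](C)[C@@H](OC)c1cc(OC)cc([N+](=O)[O-])c1OC | intermediate
17 | (2R,3S,4Z,6S,7R,8S,10S,11R)-1-[(4R)-4-benzyl-2-thioxo-1,3-thiazolidin-3-yl]-3-[(tert-butyldimethylsilyl)oxy]-11-(2,5-dimethoxy-3-nitrophenyl)-2,7,8,11-tetramethoxy-4,6,10-trimethylundec-4-en-1-one | S=C1SC[C@@H](Cc2ccccc2)N1C(=O)[C@H](OC)[C@@H](O[Si](C)(C)C(C)(C)C)/C(C)=C\[C@H](C)[C@@H](OC)[C@@H](OC)C[C@H](C)[C@@H](OC)c1cc(OC)cc([N+](=O)[O-])c1OC | intermediate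
18 | (2R,3S,4Z,6S,7R,8S,10S,11R)-3-[(tert-butyldimethylsilyl)oxy]-11-(2,5-dimethoxy-3-nitrophenyl)-2,7,8,11-tetramethoxy-4,6,10-trimethylundec-4-enal | O=C[C@H](OC)[C@@H](O[Si](C)(C)C(C)(C)C)/C(C)=C\[C@H](C)[C@@H](OC)[C@@H](OC)C[C@H](C)[C@@H](OC)c1cc(OC)cc([N+](=O)[O-])c1OC | intermediate
19 | tert-butyl{[(3S,4S,5Z,7S,8R,9S,11S,12R)-12-(2,5-dimethoxy-3-nitrophenyl)-3,8,9,12-tetramethoxy-5,7,11-trimethyldodec-5-en-1-yn-4-yl]oxy}dimethylsilane | C#C[C@H](OC)[C@@H](O[Si](C)(C)C(C)(C)C)/C(C)=C\[C@H](C)[C@@H](OC)[C@@H](OC)C[C@H](C)[C@@H](OC)c1cc(OC)cc([N+](=O)[O-])c1OC | intermediate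
20 | tert-butyl{[(4S,5S,6Z,8S,9R,10S,12S,13R)-13-(2,5-dimethoxy-3-nitrophenyl)-4,9,10,13-tetramethoxy-6,8,12-trimethyltridec-6-en-2-yn-5-yl]oxy}dimethylsilane | CC#C[C@H](OC)[C@@H](O[Si](C)(C)C(C)(C)C)/C(C)=C\[C@H](C)[C@@H](OC)[C@@H](OC)C[C@H](C)[C@@H](OC)c1cc(OC)cc([N+](=O)[O-])c1OC | intermediate
21 | 3-[(1R,2S,4S,5R,6S,7Z,9S,10S)-9-[(tert-butyldimethylsilyl)oxy]-1,4,5,10-tetramethoxy-2,6,8-trimethyltridec-7-en-11-yn-1-yl]-2,5-dimethoxyaniline | CC#C[C@H](OC)[C@@H](O[Si](C)(C)C(C)(C)C)/C(C)=C\[C@H](C)[C@@H](OC)[C@@H](OC)C[C@H](C)[C@@H](OC)c1cc(OC)cc(N)c1OC | intermediate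
22 | but-2-ynal | CC#CC=O | starting material
23 | methyl (2Z)-2-methylhex-2-en-4-ynoate | COC(=O)/C(C)=C\C#CC | intermediate
24 | (2Z)-2-methylhex-2-en-4-ynoic acid | OC(=O)/C(C)=C\C#CC | intermediate
25 | (2Z)-2-methylhex-2-en-4-ynoyl chloride | ClC(=O)/C(C)=C\C#CC | intermediate
26 | (2Z)-N-{3-[(1R,2S,4S,5R,6S,7Z,9S,10S)-9-[(tert-butyldimethylsilyl)oxy]-1,4,5,10-tetramethoxy-2,6,8-trimethyltridec-7-en-11-yn-1-yl]-2,5-dimethoxyphenyl}-2-methylhex-2-en-4-ynamide | CC#C[C@H](OC)[C@@H](O[Si](C)(C)C(C)(C)C)/C(C)=C\[C@H](C)[C@@H](OC)[C@@H](OC)C[C@H](C)[C@@H](OC)c1cc(OC)cc(NC(=O)/C(C)=C\C#CC)c1OC | intermediate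
27 | cycloalkyne lactam: 4,5-didehydro-7-O-tert-butyldimethylsilyl-7-O-decarbamoyl-18,21-di-O-methyl derivative of 33 (2Z,8Z; 6S,7S,10S,11R,12S,14S,15R) | CO[C@H]1[C@@H](OC)C[C@H](C)[C@@H](OC)c2cc(OC)cc(c2OC)NC(=O)/C(C)=C\C#C[C@H](OC)[C@@H](O[Si](C)(C)C(C)(C)C)/C(C)=C\[C@@H]1C | intermediate
28 | 7-O-tert-butyldimethylsilyl-7-O-decarbamoyl-18,21-di-O-methyl derivative of 33 (2Z,4Z,8Z) | CO[C@H]1[C@@H](OC)C[C@H](C)[C@@H](OC)c2cc(OC)cc(c2OC)NC(=O)/C(C)=C\C=C/[C@H](OC)[C@@H](O[Si](C)(C)C(C)(C)C)/C(C)=C\[C@@H]1C | intermediate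
29 | 7-O-decarbamoyl-18,21-di-O-methyl derivative of 33 (free C7 hydroxyl) | CO[C@H]1[C@@H](OC)C[C@H](C)[C@@H](OC)c2cc(OC)cc(c2OC)NC(=O)/C(C)=C\C=C/[C@H](OC)[C@@H](O)/C(C)=C\[C@@H]1C | intermediate
30 | 7-O-[N-(trichloroacetyl)carbamoyl] derivative of 29 | CO[C@H]1[C@@H](OC)C[C@H](C)[C@@H](OC)c2cc(OC)cc(c2OC)NC(=O)/C(C)=C\C=C/[C@H](OC)[C@@H](OC(=O)NC(=O)C(Cl)(Cl)Cl)/C(C)=C\[C@@H]1C | intermediate
31 | 18,21-di-O-methyl ether of 33 | CO[C@H]1[C@@H](OC)C[C@H](C)[C@@H](OC)c2cc(OC)cc(c2OC)NC(=O)/C(C)=C\C=C/[C@H](OC)[C@@H](OC(N)=O)/C(C)=C\[C@@H]1C | intermediate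
32 | 18,21-quinone of 33 (1,4-benzoquinone with carbonyls at C18 and C21) | CO[C@H]1[C@@H](OC)C[C@H](C)[C@@H](OC)C2=CC(=O)C=C(C2=O)NC(=O)/C(C)=C\C=C/[C@H](OC)[C@@H](OC(N)=O)/C(C)=C\[C@@H]1C | intermediate
33 | [(4Z,6Z,8S,9S,10Z,12S,13R,14S,16S,17R)-20,22-dihydroxy-8,13,14,17-tetramethoxy-4,10,12,16-tetramethyl-3-oxo-2-azabicyclo[16.3.1]docosa-1(22),4,6,10,18,20-hexaen-9-yl] carbamate | CO[C@H]1[C@@H](OC)C[C@H](C)[C@@H](OC)c2cc(O)cc(c2O)NC(=O)/C(C)=C\C=C/[C@H](OC)[C@@H](OC(N)=O)/C(C)=C\[C@@H]1C | target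

## Step count and least certain steps

Total: 25 steps. Longest linear sequence: 22 steps (steps 1–11, 13–17, 20–25); steps 12, 18 and 19 make the two side fragments.

**Step 21 (key step).** The most likely failures are deactivation of the alkylidyne by the anilide N–H or by chelation to the ether array, and oligomerisation because the hindered propargylic alkyne next to the silyl ether engages slowly. The fallback moves the ring closure to the amide bond and sets out from 19. Sonogashira coupling (Pd(PPh3)2Cl2, CuI, Et3N) with methyl (2Z)-3-iodo-2-methylprop-2-enoate should give methyl (2Z,6S,7S,8Z,10S,11R,12S,14S,15R)-7-[(tert-butyldimethylsilyl)oxy]-15-(2,5-dimethoxy-3-nitrophenyl)-6,11,12,15-tetramethoxy-2,8,10,14-tetramethylpentadeca-2,8-dien-4-ynoate F1. Reduction with Zn and NH4Cl gives the corresponding aniline ester F2, and LiOH gives the amino acid F3. Lactamisation at high dilution (bis(2-oxo-3-oxazolidinyl)phosphinic chloride, i-Pr2NEt, toluene) comes back to the route at 27. The risk to C2=C3 on activation is then accepted.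

**Step 5.** The most likely failure is erosion of configuration at C12, because the α-acyloxy aldehyde can re-enter the enamine cycle, together with only moderate facial control by the catalyst. The fallback forms the C11–C12 bond by carbonyl addition instead of the C12–O bond and sets out from 4.
- Hydroboration (9-BBN, then NaBO3) gives (3S,4R)-4-(2,5-dimethoxy-3-nitrophenyl)-4-methoxy-3-methylbutan-1-ol F4.
- Dess–Martin oxidation gives the aldehyde (3S,4R)-4-(2,5-dimethoxy-3-nitrophenyl)-4-methoxy-3-methylbutanal F5.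
- Ligand-controlled addition of (E)-hex-1-enylzinc (from 1-hexyne, dicyclohexylborane and Et2Zn, with the amino alcohol ligand enantiomer that gives 12S) gives (1R,2S,4S,5E)-1-(2,5-dimethoxy-3-nitrophenyl)-1-methoxy-2-methyldec-5-en-4-ol F6.
- Methylation (NaH, MeI) gives (1R,2S,4S,5E)-1-(2,5-dimethoxy-3-nitrophenyl)-1,4-dimethoxy-2-methyldec-5-ene F7.
- Ozonolysis gives (2S,4S,5R)-5-(2,5-dimethoxy-3-nitrophenyl)-2,5-dimethoxy-4-methylpentanal F8.
- Crotylboration with the reagent of step 2 gives (3S,4R,5S,7S,8R)-8-(2,5-dimethoxy-3-nitrophenyl)-5,8-dimethoxy-3,7-dimethyloct-1-en-4-ol F9.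
- Methylation of F9 comes back to the route at 9.

**Step 13.** The most likely failure is Z to E isomerisation of enal 13 under the titanium Lewis acid and amine, or poor facial selectivity if the remote C10 centre is mismatched. The fallback uses a boron enolate, which needs no strong Lewis acid, and releases the aldehyde by another path; it sets out from 13.
- (4R)-4-Benzyl-3-(methoxyacetyl)-1,3-oxazolidin-2-one F10 is made from (R)-4-benzyl-1,3-oxazolidin-2-one and methoxyacetyl chloride.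
- Its dibutylboron enolate (Bu2BOTf, Et3N, −78 °C) adds to 13 to give (4R)-4-benzyl-3-[(2R,3S,4Z,6S,7R,8S,10S,11R)-11-(2,5-dimethoxy-3-nitrophenyl)-3-hydroxy-2,7,8,11-tetramethoxy-4,6,10-trimethylundec-4-enoyl]-1,3-oxazolidin-2-one F11.
- Transamination (AlMe3, MeONHMe·HCl) gives the Weinreb amide (2R,3S,4Z,6S,7R,8S,10S,11R)-11-(2,5-dimethoxy-3-nitrophenyl)-3-hydroxy-N,2,7,8,11-pentamethoxy-N,4,6,10-tetramethylundec-4-enamide F12.
- Silylation (t-BuMe2SiOTf, 2,6-lutidine) gives its 3-O-tert-butyldimethylsilyl ether F13.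
- Reduction of F13 with i-Bu2AlH gives aldehyde 18, and the homologation of step 15 comes back to the route at 19.

**Step 22.** The most likely failures are over-reduction or stalling on the metal surface, and metal-promoted cyclisation of the amide onto the triple bond of the (2Z)-en-4-ynamide. The fallback replaces surface reduction by stoichiometric syn hydrometalation and protonolysis and sets out from 27. Dicyclohexylborane (THF, 0 °C) should add across the triple bond to give the alkenylborane F14 (C4-boryl isomer shown; the C5-boryl isomer leads to the same product). Protodeboronation with acetic acid then comes back to the route at 28.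

## Further compounds

F1 | step 21 | methyl (2Z,6S,7S,8Z,10S,11R,12S,14S,15R)-7-[(tert-butyldimethylsilyl)oxy]-15-(2,5-dimethoxy-3-nitrophenyl)-6,11,12,15-tetramethoxy-2,8,10,14-tetramethylpentadeca-2,8-dien-4-ynoate | COC(=O)/C(C)=C\C#C[C@H](OC)[C@@H](O[Si](C)(C)C(C)(C)C)/C(C)=C\[C@H](C)[C@@H](OC)[C@@H](OC)C[C@H](C)[C@@H](OC)c1cc(OC)cc([N+](=O)[O-])c1OC
F2 | step 21 | methyl (2Z,6S,7S,8Z,10S,11R,12S,14S,15R)-15-(3-amino-2,5-dimethoxyphenyl)-7-[(tert-butyldimethylsilyl)oxy]-6,11,12,15-tetramethoxy-2,8,10,14-tetramethylpentadeca-2,8-dien-4-ynoate | COC(=O)/C(C)=C\C#C[C@H](OC)[C@@H](O[Si](C)(C)C(C)(C)C)/C(C)=C\[C@H](C)[C@@H](OC)[C@@H](OC)C[C@H](C)[C@@H](OC)c1cc(OC)cc(N)c1OC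
F3 | step 21 | (2Z,6S,7S,8Z,10S,11R,12S,14S,15R)-15-(3-amino-2,5-dimethoxyphenyl)-7-[(tert-butyldimethylsilyl)oxy]-6,11,12,15-tetramethoxy-2,8,10,14-tetramethylpentadeca-2,8-dien-4-ynoic acid | OC(=O)/C(C)=C\C#C[C@H](OC)[C@@H](O[Si](C)(C)C(C)(C)C)/C(C)=C\[C@H](C)[C@@H](OC)[C@@H](OC)C[C@H](C)[C@@H](OC)c1cc(OC)cc(N)c1OC
F4 | step 5 | (3S,4R)-4-(2,5-dimethoxy-3-nitrophenyl)-4-methoxy-3-methylbutan-1-ol | OCC[C@H](C)[C@@H](OC)c1cc(OC)cc([N+](=O)[O-])c1OC
F5 | step 5 | (3S,4R)-4-(2,5-dimethoxy-3-nitrophenyl)-4-methoxy-3-methylbutanal | O=CC[C@H](C)[C@@H](OC)c1cc(OC)cc([N+](=O)[O-])c1OC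
F6 | step 5 | (1R,2S,4S,5E)-1-(2,5-dimethoxy-3-nitrophenyl)-1-methoxy-2-methyldec-5-en-4-ol | CCCC/C=C/[C@@H](O)C[C@H](C)[C@@H](OC)c1cc(OC)cc([N+](=O)[O-])c1OC
F7 | step 5 | (1R,2S,4S,5E)-1-(2,5-dimethoxy-3-nitrophenyl)-1,4-dimethoxy-2-methyldec-5-ene | CCCC/C=C/[C@@H](OC)C[C@H](C)[C@@H](OC)c1cc(OC)cc([N+](=O)[O-])c1OC
F8 | step 5 | (2S,4S,5R)-5-(2,5-dimethoxy-3-nitrophenyl)-2,5-dimethoxy-4-methylpentanal | O=C[C@@H](OC)C[C@H](C)[C@@H](OC)c1cc(OC)cc([N+](=O)[O-])c1OC
F9 | step 5 | (3S,4R,5S,7S,8R)-8-(2,5-dimethoxy-3-nitrophenyl)-5,8-dimethoxy-3,7-dimethyloct-1-en-4-ol | C=C[C@H](C)[C@@H](O)[C@@H](OC)C[C@H](C)[C@@H](OC)c1cc(OC)cc([N+](=O)[O-])c1OC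
F10 | step 13 | (4R)-4-benzyl-3-(methoxyacetyl)-1,3-oxazolidin-2-one | COCC(=O)N1C(=O)OC[C@H]1Cc1ccccc1
F11 | step 13 | (4R)-4-benzyl-3-[(2R,3S,4Z,6S,7R,8S,10S,11R)-11-(2,5-dimethoxy-3-nitrophenyl)-3-hydroxy-2,7,8,11-tetramethoxy-4,6,10-trimethylundec-4-enoyl]-1,3-oxazolidin-2-one | O=C1OC[C@@H](Cc2ccccc2)N1C(=O)[C@H](OC)[C@@H](O)/C(C)=C\[C@H](C)[C@@H](OC)[C@@H](OC)C[C@H](C)[C@@H](OC)c1cc(OC)cc([N+](=O)[O-])c1OC
F12 | step 13 | (2R,3S,4Z,6S,7R,8S,10S,11R)-11-(2,5-dimethoxy-3-nitrophenyl)-3-hydroxy-N,2,7,8,11-pentamethoxy-N,4,6,10-tetramethylundec-4-enamide | CON(C)C(=O)[C@H](OC)[C@@H](O)/C(C)=C\[C@H](C)[C@@H](OC)[C@@H](OC)C[C@H](C)[C@@H](OC)c1cc(OC)cc([N+](=O)[O-])c1OC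
F13 | step 13 | (2R,3S,4Z,6S,7R,8S,10S,11R)-3-[(tert-butyldimethylsilyl)oxy]-11-(2,5-dimethoxy-3-nitrophenyl)-N,2,7,8,11-pentamethoxy-N,4,6,10-tetramethylundec-4-enamide | CON(C)C(=O)[C@H](OC)[C@@H](O[Si](C)(C)C(C)(C)C)/C(C)=C\[C@H](C)[C@@H](OC)[C@@H](OC)C[C@H](C)[C@@H](OC)c1cc(OC)cc([N+](=O)[O-])c1OC
F14 | step 22 | 4-(dicyclohexylboryl) derivative of 28 (alkenylborane from syn hydroboration of 27; 2Z,4Z,8Z) | CO[C@H]1[C@@H](OC)C[C@H](C)[C@@H](OC)c2cc(OC)cc(c2OC)NC(=O)/C(C)=C\C(B(C3CCCCC3)C3CCCCC3)=C/[C@H](OC)[C@@H](O[Si](C)(C)C(C)(C)C)/C(C)=C\[C@@H]1C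
A1 | alternative 1 | (2Z,4Z,6S,7S,8Z,10S,11R,12S,14S,15R)-15-(3-amino-2,5-dimethoxyphenyl)-7-[(tert-butyldimethylsilyl)oxy]-6,11,12,15-tetramethoxy-2,8,10,14-tetramethylpentadeca-2,4,8-trienoic acid | OC(=O)/C(C)=C\C=C/[C@H](OC)[C@@H](O[Si](C)(C)C(C)(C)C)/C(C)=C\[C@H](C)[C@@H](OC)[C@@H](OC)C[C@H](C)[C@@H](OC)c1cc(OC)cc(N)c1OC
A2 | alternative 2 | (3S,4S,5Z,7S,8R,9S,11S,12R)-12-{2,5-dimethoxy-3-[(2Z)-2-methylpenta-2,4-dienamido]phenyl}-3,8,9,12-tetramethoxy-5,7,11-trimethyldodeca-1,5-dien-4-yl carbamate | C=C[C@H](OC)[C@@H](OC(N)=O)/C(C)=C\[C@H](C)[C@@H](OC)[C@@H](OC)C[C@H](C)[C@@H](OC)c1cc(OC)cc(NC(=O)/C(C)=C\C=C)c1OC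
A3 | alternative 3 | (2Z,4Z,6S)-N-{3-[(1R,2S,4S,5R,6S,7Z)-8-iodo-1,4,5-trimethoxy-2,6-dimethylnon-7-en-1-yl]-2,5-dimethoxyphenyl}-6-methoxy-2-methyl-7-oxohepta-2,4-dienamide | I/C(C)=C\[C@H](C)[C@@H](OC)[C@@H](OC)C[C@H](C)[C@@H](OC)c1cc(OC)cc(NC(=O)/C(C)=C\C=C/[C@H](OC)C=O)c1OC
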